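Ring C is opened at the aryl ether bond O1–C8a. The C4 carbonyl sits on C4a, ortho to C8a, so a fluorine on C8a of ring A is an activated leaving group, and the C2 oxygen is placed for a six-membered closure. The precursor is an open-chain (S)-aldol: a 2-fluoroaryl ketone whose C2 carbinol is set by asymmetric transfer hydrogenation. Its alkoxide closes ring C by intramolecular SNAr in one operation, with C2 untouched. The 3-oxygen then enters trans to phenyl by Rubottom oxidation, is acylated with (S)-2-methylbutanoic anhydride, and the benzyl ethers are removed.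

Key step: step 5

Assumption: 5-fluororesorcinol and (S)-2-methylbutanoic anhydride are taken as catalogue compounds; diketone 7 is drawn in the diketo form although it should exist mainly as its chelated enol.

Step 1
Reactants: 1 5-fluororesorcinol; 2 acetic acid
Product: 3 1-(2-fluoro-4,6-dihydroxyphenyl)ethanone
Conditions: AcOH (excess), ZnCl2, 140 °C
Reagents that add atoms: none
Why: Nencki (Friedel–Crafts) acylation should go para to one hydroxyl and ortho to the other, because the site between the two hydroxyls is the more hindered one, and the product is held as a hydrogen-bonded ortho-hydroxy ketone.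

Step 2
Reactants: 3 1-(2-fluoro-4,6-dihydroxyphenyl)ethanone
Product: 4 1-[2,4-bis(benzyloxy)-6-fluorophenyl]ethanone
Conditions: BnBr (2.5 equiv), K2CO3, DMF, 60 °C
Reagents that add atoms: benzyl bromide, BrCc1ccccc1
Why: Williamson etherification of both phenols; the chelated ortho-hydroxyl needs DMF and warming, and the ring fluoride should be inert to phenoxide at this temperature.

Step 3
Reactants: 4 1-[2,4-bis(benzyloxy)-6-fluorophenyl]ethanone; 5 benzoyl chloride
Product: 7 1-[2,4-bis(benzyloxy)-6-fluorophenyl]-3-phenylpropane-1,3-dione, via lithium enolate 6 (not isolated)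
Conditions: LiHMDS (2.2 equiv), THF, −78 °C; then 5, −78 → 0 °C; 1 M HCl
Reagents that add atoms: none
Why: Claisen-type C-acylation of the kinetic lithium enolate; the second equivalent of base captures the product as its chelated lithium diketonate, which stops further acylation and is too cold to attack the ring fluoride.

Step 4
Reactants: 7 1-[2,4-bis(benzyloxy)-6-fluorophenyl]-3-phenylpropane-1,3-dione
Product: 8 (3S)-1-[2,4-bis(benzyloxy)-6-fluorophenyl]-3-hydroxy-3-phenylpropan-1-one
Conditions: RuCl[(S,S)-TsDPEN](p-cymene) (2 mol %), HCO2H/Et3N (5:2), DMF, 30 °C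
Reagents that add atoms: none
Why: Noyori–Ikariya asymmetric transfer hydrogenation should reduce only the unhindered benzoyl carbonyl (the di-ortho-substituted, electron-rich aryl ketone is shielded), and the (S,S)-diamine ligand sets the carbinol as (S) with the same facial preference as for acetophenone.

Step 5
Reactants: 8 (3S)-1-[2,4-bis(benzyloxy)-6-fluorophenyl]-3-hydroxy-3-phenylpropan-1-one
Product: 11 (2S)-5,7-bis(benzyloxy)-2-phenyl-2,3-dihydro-4H-chromen-4-one, via sodium alkoxide 9 (not isolated), via Meisenheimer adduct 10 (not isolated)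
Conditions: NaH (1.05 equiv), THF/DMF (4:1), −20 → 0 °C
Reagents that add atoms: none
Why: Deprotonation gives alkoxide 9, whose oxygen adds to C8a, the ring carbon ortho to the ketone, to give adduct 10 with the charge taken up by the C4 carbonyl, and loss of fluoride restores ring A. The closest known reaction type is the intramolecular SNAr of ortho-fluoroaryl ketones used to make chromones and chroman-4-ones. Ring C closes as a six-membered ring by attack on a trigonal aromatic carbon, formally 6-endo-trig with respect to the C8a=C4a–C4=O unit, with the C–F bond exocyclic. No stereocentre is formed, and C2 keeps its configuration because its C–O bond is never broken, so the (S)-carbinol becomes (2S) in ring C. The step needs chemoselectivity over retro-aldol cleavage and dehydration, which stoichiometric irreversible deprotonation at low temperature and the high effective molarity of the six-membered closure should secure, and site selectivity for C–F over the equally ortho C–OBn carbon, which the far better leaving-group ability of fluoride secures. The two benzyloxy groups are meta to C8a and therefore do not deactivate it by resonance.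

Step 6
Reactants: 11 (2S)-5,7-bis(benzyloxy)-2-phenyl-2,3-dihydro-4H-chromen-4-one
Product: 12 (2S)-5,7-bis(benzyloxy)-2-phenyl-4-[(trimethylsilyl)oxy]-2H-chromene
Conditions: TMSOTf (1.3 equiv), Et3N (2 equiv), CH2Cl2, 0 °C; pentane extraction
Reagents that add atoms: trimethylsilyl trifluoromethanesulfonate, C[Si](C)(C)OS(=O)(=O)C(F)(F)F
Why: Soft enolisation with silyl triflate and amine traps the C3–C4 enol without forming a free enolate, so retro-oxa-Michael opening of ring C and loss of the C2 configuration should be avoided.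

Step 7
Reactants: 12 (2S)-5,7-bis(benzyloxy)-2-phenyl-4-[(trimethylsilyl)oxy]-2H-chromene
Product: 14 (2R,3R)-5,7-bis(benzyloxy)-3-hydroxy-2-phenyl-2,3-dihydro-4H-chromen-4-one, via silyloxy epoxide 13 (not isolated)
Conditions: DMDO (1.2 equiv, acetone), CH2Cl2, −40 → 0 °C; then 1 M HCl, THF, 0 °C
Reagents that add atoms: dimethyldioxirane, CC1(C)OO1
Why: Rubottom oxidation; oxygen should be delivered to the enol ether face anti to the C2 phenyl group, so the new C3 carbinol is trans to C2 (3R), which is also the thermodynamically preferred diequatorial arrangement.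

Step 8
Reactants: 14 (2R,3R)-5,7-bis(benzyloxy)-3-hydroxy-2-phenyl-2,3-dihydro-4H-chromen-4-one; 15 (S)-2-methylbutanoic anhydride
Product: 16 (2R,3R)-5,7-bis(benzyloxy)-4-oxo-2-phenyl-3,4-dihydro-2H-chromen-3-yl (2S)-2-methylbutanoate
Conditions: 15 (1.5 equiv), DMAP (10 mol %), pyridine/CH2Cl2, 0 °C → rt
Reagents that add atoms: none
Why: DMAP-catalysed acyl transfer to the secondary 3-hydroxyl; a preformed anhydride avoids carbodiimide activation and ketene formation, so the (S) centre of the acyl group and the C3 centre should stay intact.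

Step 9
Reactants: 16 (2R,3R)-5,7-bis(benzyloxy)-4-oxo-2-phenyl-3,4-dihydro-2H-chromen-3-yl (2S)-2-methylbutanoate
Product: 17 (2R,3R)-5,7-dihydroxy-4-oxo-2-phenyl-3,4-dihydro-2H-chromen-3-yl (2S)-2-methylbutanoate (target)
Conditions: H2 (1 atm), Pd/C (10 %), EtOAc, rt
Reagents that add atoms: none
Why: Hydrogenolysis of the two aryl benzyl ethers should be much faster than cleavage of the cyclic benzylic C2–O1 bond or reduction of the hydrogen-bonded C4 ketone, and the ester is inert.

Compound list
1 | 5-fluororesorcinol (5-fluorobenzene-1,3-diol) | Oc1cc(O)cc(F)c1 | starting material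
2 | acetic acid | CC(=O)O | starting material
3 | 1-(2-fluoro-4,6-dihydroxyphenyl)ethanone | CC(=O)c1c(O)cc(O)cc1F | intermediate
4 | 1-[2,4-bis(benzyloxy)-6-fluorophenyl]ethanone | CC(=O)c1c(F)cc(OCc2ccccc2)cc1OCc1ccccc1 | intermediate
5 | benzoyl chloride | O=C(Cl)c1ccccc1 | starting material
6 | lithium enolate of 4 (formed in the flask) | [Li+].[O-]C(=C)c1c(F)cc(OCc2ccccc2)cc1OCc1ccccc1 | intermediate
7 | 1-[2,4-bis(benzyloxy)-6-fluorophenyl]-3-phenylpropane-1,3-dione | O=C(CC(=O)c1c(F)cc(OCc2ccccc2)cc1OCc1ccccc1)c1ccccc1 | intermediate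
8 | (3S)-1-[2,4-bis(benzyloxy)-6-fluorophenyl]-3-hydroxy-3-phenylpropan-1-one | O[C@@H](CC(=O)c1c(F)cc(OCc2ccccc2)cc1OCc1ccccc1)c1ccccc1 | intermediate
9 | sodium alkoxide of 8 (formed in the flask) | [Na+].[O-][C@@H](CC(=O)c1c(F)cc(OCc2ccccc2)cc1OCc1ccccc1)c1ccccc1 | intermediate
10 | Meisenheimer adduct: sodium (2S)-5,7-bis(benzyloxy)-8a-fluoro-2-phenyl-3,8a-dihydro-2H-chromen-4-olate (formed in the flask, C8a unassigned) | [Na+].[O-]C1=C2C(OCc3ccccc3)=CC(OCc3ccccc3)=CC2(F)O[C@H](c2ccccc2)C1 | intermediate
11 | (2S)-5,7-bis(benzyloxy)-2-phenyl-2,3-dihydro-4H-chromen-4-one | O=C1C[C@@H](c2ccccc2)Oc2cc(OCc3ccccc3)cc(OCc3ccccc3)c12 | intermediate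
12 | (2S)-5,7-bis(benzyloxy)-2-phenyl-4-[(trimethylsilyl)oxy]-2H-chromene | C[Si](C)(C)OC1=C[C@@H](c2ccccc2)Oc2cc(OCc3ccccc3)cc(OCc3ccccc3)c12 | intermediate
13 | (2R,3R,4R)-5,7-bis(benzyloxy)-3,4-epoxy-2-phenyl-4-[(trimethylsilyl)oxy]chromane, epoxide oxygen anti to phenyl (formed in the flask) | C[Si](C)(C)O[C@@]12O[C@@H]1[C@@H](c1ccccc1)Oc1cc(OCc3ccccc3)cc(OCc3ccccc3)c12 | intermediate
14 | (2R,3R)-5,7-bis(benzyloxy)-3-hydroxy-2-phenyl-2,3-dihydro-4H-chromen-4-one | O[C@H]1C(=O)c2c(OCc3ccccc3)cc(OCc3ccccc3)cc2O[C@@H]1c1ccccc1 | intermediate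
15 | (S)-2-methylbutanoic anhydride | CC[C@H](C)C(=O)OC(=O)[C@@H](C)CC | starting material
16 | (2R,3R)-5,7-bis(benzyloxy)-4-oxo-2-phenyl-3,4-dihydro-2H-chromen-3-yl (2S)-2-methylbutanoate | CC[C@H](C)C(=O)O[C@H]1C(=O)c2c(OCc3ccccc3)cc(OCc3ccccc3)cc2O[C@@H]1c1ccccc1 | intermediate
17 | (2R,3R)-5,7-dihydroxy-4-oxo-2-phenyl-3,4-dihydro-2H-chromen-3-yl (2S)-2-methylbutanoate | CC[C@H](C)C(=O)O[C@H]1C(=O)c2c(O)cc(O)cc2O[C@@H]1c1ccccc1 | target

Total step count: 9. Longest linear sequence: 9 steps (1 → 17).

Steps most likely to fail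

Step 5. The β-alkoxide may fragment by retro-aldol and re-add, which would erode the C2 configuration, or may dehydrate to the chalcone before ring closure occurs. The fallback sets out from diketone 7 and moves the ring closure to a stage with no β-alkoxide. K2CO3 in DMF at 80 °C should close ring C by SNAr of the enol oxygen onto the C–F carbon to give 5,7-bis(benzyloxy)-2-phenyl-4H-chromen-4-one F1. Enantioselective hydrogenation of the pyranone ring (H2, Ru(cod)(2-methylallyl)2 with a chiral N-heterocyclic carbene ligand, antipode chosen for 2S) should give (2S,4S)-5,7-bis(benzyloxy)-2-phenylchroman-4-ol F2. Oxidation of the C4 carbinol with Dess–Martin periodinane returns to the route at flavanone 11.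

Step 4. Hydride transfer to the strongly chelated enol form of the diketone may be sluggish, with poor facial discrimination. The fallback sets out from ketone 4 and makes the stereocentre by C–C bond formation instead of C=O reduction. TMSOTf and Et3N should give the silyl enol ether {1-[2,4-bis(benzyloxy)-6-fluorophenyl]ethenyl}oxy(trimethyl)silane F3. A Mukaiyama aldol addition to benzaldehyde (SiCl4, chiral bisphosphoramide 5 mol %, the antipode that exposes the Si face of the aldehyde, CH2Cl2, −78 °C) returns to the route at aldol 8.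

Step 7. Oxygen transfer may lose facial selectivity at C3, or the electron-rich ring A and the benzylic ethers may be oxidised in competition. The fallback sets out from flavanone 11 and bypasses both the silyl enol ether and the dioxirane. Direct enol acetoxylation with Pb(OAc)4 in AcOH/benzene at 60 °C should give (2R,3R)-5,7-bis(benzyloxy)-4-oxo-2-phenyl-3,4-dihydro-2H-chromen-3-yl acetate F4, with the acetate trans to phenyl. Acid-catalysed methanolysis (HCl, MeOH, rt) returns to the route at alcohol 14.

Further compounds
F1 | step 5 | 5,7-bis(benzyloxy)-2-phenyl-4H-chromen-4-one | O=c1cc(-c2ccccc2)oc2cc(OCc3ccccc3)cc(OCc3ccccc3)c12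
F2 | step 5 | (2S,4S)-5,7-bis(benzyloxy)-2-phenylchroman-4-ol | O[C@H]1C[C@@H](c2ccccc2)Oc2cc(OCc3ccccc3)cc(OCc3ccccc3)c12
F3 | step 4 | {1-[2,4-bis(benzyloxy)-6-fluorophenyl]ethenyl}oxy(trimethyl)silane | C=C(O[Si](C)(C)C)c1c(F)cc(OCc2ccccc2)cc1OCc1ccccc1
F4 | step 7 | (2R,3R)-5,7-bis(benzyloxy)-4-oxo-2-phenyl-3,4-dihydro-2H-chromen-3-yl acetate | CC(=O)O[C@H]1C(=O)c2c(OCc3ccccc3)cc(OCc3ccccc3)cc2O[C@@H]1c1ccccc1
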